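The plan rests on cutting ring B at C4–C4a. The feature exploited is its C1(aryl)–C2(CH3)–C3(CH3)–C4(H) edge: C2, C3 and C4 map onto the dichlorocarbene adduct of methyl tiglate, and C1, carrying ring A and the trimethoxyphenyl ring C, maps onto a tertiary carbinol. In one operation SnCl4 ionises the carbinol, the cyclopropane opens to a cation at C4 stabilised by its chlorine atoms, ring A attacks it para to its methoxy group, and loss of HCl aromatises ring B as a 4-chloronaphthalene. The precursor is a racemic diaryl(2,2-dichloro-1,3-dimethylcyclopropyl)methanol with cis methyl groups and a carbinol configuration that turns ring A towards C3. One hydrogenation then removes chlorine and benzyl.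

Key step: step 6

Numbering: target locants are used for all carbons that end up in the naphthalene (C1 carries ring C, C2 and C3 the methyl groups, C4 hydrogen, C6 the hydroxyl, C7 the methoxy group). Ring A is the oxygenated benzo ring, ring B the ring closed in step 6, ring C the trimethoxyphenyl group. In the cyclopropanes, C2 is the ring carbon bound to C1, C3 is CH(CH3) and C4 is CCl2.

Assumption: all chiral intermediates are racemic (one enantiomer drawn) and the target is achiral; the carbinol configuration given for 13 follows from two premises, approach of the aryllithium anti to the CCl2 group in step 5 and a tin bridge between the carbinol oxygen and the cis chlorine during ionisation in step 6.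

Step 1
Reactants: 1 methyl tiglate; 2 chloroform
Product: 4 rac-methyl (1S,3R)-2,2-dichloro-1,3-dimethylcyclopropane-1-carboxylate, via dichlorocarbene 3 (not isolated)
Conditions: CHCl3 (excess), 50% aq. NaOH, BnEt3NCl (cat.), 0 °C to rt
Reagents that add atoms: none
Why: Phase-transfer dichlorocyclopropanation: dichlorocarbene generated at the interface adds to the α,β-dimethyl acrylate in a concerted, suprafacial [2+1] cycloaddition, so the cis relationship of the two methyl groups of the E-alkene is carried into the ring and the two new stereocenters are set relative to each other (racemate), while the α-methyl group disfavours the competing conjugate addition of trichloromethanide.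

Step 2
Reactants: 4 rac-methyl (1S,3R)-2,2-dichloro-1,3-dimethylcyclopropane-1-carboxylate
Product: 6 rac-(1S,3R)-2,2-dichloro-N-methoxy-N,1,3-trimethylcyclopropane-1-carboxamide, via chloromagnesium N-methoxy-N-methylamide 5 (not isolated)
Conditions: MeNH(OMe)·HCl, iPrMgCl, THF, −20 °C to rt
Reagents that add atoms: N,O-dimethylhydroxylamine hydrochloride, CNOC.Cl
Why: Direct aminolysis of the ester by the magnesium amide of N,O-dimethylhydroxylamine (Weinreb amide formation), a small and strongly nucleophilic amide that should reach the carbonyl on the fully substituted ring carbon at temperatures where the Grignard base does not exchange the cyclopropyl chlorines; no stereocenter is touched.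

Step 3
Reactants: 6 rac-(1S,3R)-2,2-dichloro-N-methoxy-N,1,3-trimethylcyclopropane-1-carboxamide; 7 5-bromo-1,2,3-trimethoxybenzene
Product: 9 rac-[(1S,3R)-2,2-dichloro-1,3-dimethylcyclopropyl](3,4,5-trimethoxyphenyl)methanone, via (3,4,5-trimethoxyphenyl)lithium 8 (not isolated)
Conditions: 7, n-BuLi, THF, −78 °C; then 6, −78 to 0 °C; then H2O
Reagents that add atoms: none
Why: Bromine–lithium exchange and Weinreb ketone synthesis: the aryllithium adds once to the amide, the chelated tetrahedral adduct persists until the quench and so no tertiary alcohol can form, the ketone has no α-hydrogen to lose, and the ring stereocenters are not involved.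

Step 4
Reactants: 10 4-bromo-2-methoxyphenol
Product: 11 1-(benzyloxy)-4-bromo-2-methoxybenzene
Conditions: BnBr, K2CO3, DMF, rt
Reagents that add atoms: benzyl bromide, BrCc1ccccc1
Why: Williamson ether synthesis: the phenoxide formed with K2CO3 displaces bromide from benzyl bromide, and the aryl bromide is inert under these conditions.

Step 5
Reactants: 9 rac-[(1S,3R)-2,2-dichloro-1,3-dimethylcyclopropyl](3,4,5-trimethoxyphenyl)methanone; 11 1-(benzyloxy)-4-bromo-2-methoxybenzene
Product: 13 rac-(S)-[4-(benzyloxy)-3-methoxyphenyl][(1S,3R)-2,2-dichloro-1,3-dimethylcyclopropyl](3,4,5-trimethoxyphenyl)methanol, via [4-(benzyloxy)-3-methoxyphenyl]lithium 12 (not isolated)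
Conditions: 11, n-BuLi, THF, −78 °C; then 9, −78 °C; then H2O
Reagents that add atoms: none
Why: Bromine–lithium exchange and 1,2-addition of the aryllithium to a non-enolisable ketone; the new carbinol stereocenter is set by substrate control (1,2-induction from the quaternary ring carbon), the nucleophile approaching across the C3–H edge of the cyclopropane and away from the CCl2 group in the conformer that keeps ring C beside the C2 methyl, which places ring A on the C3 side once the hydroxyl sits next to CCl2.

Step 6
Reactants: 13 rac-(S)-[4-(benzyloxy)-3-methoxyphenyl][(1S,3R)-2,2-dichloro-1,3-dimethylcyclopropyl](3,4,5-trimethoxyphenyl)methanol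
Product: 15 6-(benzyloxy)-4-chloro-7-methoxy-2,3-dimethyl-1-(3,4,5-trimethoxyphenyl)naphthalene, via dichlorodihydronaphthalene 14 (not isolated)
Conditions: SnCl4 (1.2 equiv), CH2Cl2, −78 to −40 °C
Reagents that add atoms: none
Why: SnCl4 should bind the carbinol oxygen and the ring chlorine cis to it, so that the C1–O bond ionises from the conformer with ring A over the C3 edge and ring C beside the C2 methyl; the bisected cyclopropylcarbinyl cation then opens at the C2–C4 bond (charge onto the carbon carrying chlorine lone pairs, not onto C3 next to the withdrawing CCl2 group), giving the C1=C2 alkene with ring A cis to the C3–C4 chain and a cation at C4. The closest known reaction type is the Lewis-acid benzannulation of diaryl(2,2-dichlorocyclopropyl)methanols to 1-aryl-4-chloronaphthalenes, a cyclopropylcarbinyl-to-homoallyl cation rearrangement followed by intramolecular Friedel–Crafts alkylation. Ring B closes when the ring A carbon para to the methoxy group attacks C4 (six-membered closure by electrophilic aromatic substitution, the arene bond C4a–C8a ending inside the new ring), and dichloride 14 then loses HCl across C3–C4 to aromatise. No stereocenter is created and the three stereocenters of 13 are erased. The step must choose ring A over ring C and, within ring A, the position para to methoxy over the one flanked by it: the first is secured by the carbinol configuration of 13 under chelating activation, reinforced because closure onto ring C would have to occur ortho to a methoxy group that would end up peri to the C4 chlorines, and the second by the lower crowding para to methoxy.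

Step 7
Reactants: 15 6-(benzyloxy)-4-chloro-7-methoxy-2,3-dimethyl-1-(3,4,5-trimethoxyphenyl)naphthalene
Product: 16 3-methoxy-6,7-dimethyl-5-(3,4,5-trimethoxyphenyl)naphthalen-2-ol
Conditions: H2 (1 atm), 10% Pd/C, NaOAc, THF–MeOH, rt
Reagents that add atoms: none
Why: Heterogeneous catalytic hydrogenolysis: Pd/C cleaves the benzylic C–O bond and, with acetate taking up the HCl, the aryl C–Cl bond in the same operation, while the naphthalene core and the methyl ethers are inert at one atmosphere and no stereocenter is present.

Compound list
1 | methyl tiglate, methyl (E)-2-methylbut-2-enoate | C/C=C(\C)C(=O)OC | starting material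
2 | chloroform | ClC(Cl)Cl | starting material
3 | dichlorocarbene | Cl[C]Cl | intermediate
4 | rac-methyl (1S,3R)-2,2-dichloro-1,3-dimethylcyclopropane-1-carboxylate (methyl groups cis, ester trans to the C3 methyl) | COC(=O)[C@]1(C)[C@@H](C)C1(Cl)Cl | intermediate
5 | chloromagnesium N-methoxy-N-methylamide | CON(C)[Mg]Cl | intermediate
6 | rac-(1S,3R)-2,2-dichloro-N-methoxy-N,1,3-trimethylcyclopropane-1-carboxamide | CON(C)C(=O)[C@]1(C)[C@@H](C)C1(Cl)Cl | intermediate
7 | 5-bromo-1,2,3-trimethoxybenzene | COc1cc(Br)cc(OC)c1OC | starting material
8 | (3,4,5-trimethoxyphenyl)lithium | [Li]c1cc(OC)c(OC)c(OC)c1 | intermediate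
9 | rac-[(1S,3R)-2,2-dichloro-1,3-dimethylcyclopropyl](3,4,5-trimethoxyphenyl)methanone | COc1cc(cc(OC)c1OC)C(=O)[C@]1(C)[C@@H](C)C1(Cl)Cl | intermediate
10 | 4-bromo-2-methoxyphenol | COc1cc(Br)ccc1O | starting material
11 | 1-(benzyloxy)-4-bromo-2-methoxybenzene | COc1cc(Br)ccc1OCc1ccccc1 | intermediate
12 | [4-(benzyloxy)-3-methoxyphenyl]lithium | [Li]c1ccc(OCc2ccccc2)c(OC)c1 | intermediate
13 | rac-(S)-[4-(benzyloxy)-3-methoxyphenyl][(1S,3R)-2,2-dichloro-1,3-dimethylcyclopropyl](3,4,5-trimethoxyphenyl)methanol (methyl groups cis; carbinol C1 bound to ring carbon C2) | O[C@@](c1ccc(OCc2ccccc2)c(OC)c1)(c1cc(OC)c(OC)c(OC)c1)[C@]1(C)[C@@H](C)C1(Cl)Cl | intermediate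
14 | rac-(2R)-7-(benzyloxy)-1,1-dichloro-6-methoxy-2,3-dimethyl-4-(3,4,5-trimethoxyphenyl)-1,2-dihydronaphthalene (the 4,4-dichloro-3,4-dihydro compound in target numbering) | COc1cc2c(cc1OCc1ccccc1)C(Cl)(Cl)[C@H](C)C(C)=C2c1cc(OC)c(OC)c(OC)c1 | intermediate
15 | 6-(benzyloxy)-4-chloro-7-methoxy-2,3-dimethyl-1-(3,4,5-trimethoxyphenyl)naphthalene | COc1cc2c(-c3cc(OC)c(OC)c(OC)c3)c(C)c(C)c(Cl)c2cc1OCc1ccccc1 | intermediate
16 | 3-methoxy-6,7-dimethyl-5-(3,4,5-trimethoxyphenyl)naphthalen-2-ol (6-hydroxy-7-methoxy-2,3-dimethyl-1-(3,4,5-trimethoxyphenyl)naphthalene in target numbering) | COc1cc2c(-c3cc(OC)c(OC)c(OC)c3)c(C)c(C)cc2cc1O | target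

Total step count: 7. Longest linear sequence: 6 steps (steps 1, 2, 3, 5, 6, 7 from methyl tiglate); step 4 is a one-step side branch.

Steps most likely to fail

Step 6. The doubly aryl-stabilised cation may rotate about C1–C2 before the ring opens, or the tin may bind the aryl ether oxygens and not bridge oxygen and chlorine, so that closure leaks onto ring C; partial loss of the benzyl group under the Lewis acid is a lesser concern. The fallback sets out from 6 and comes back to the route at 16. It removes the regiochemical question by keeping only one aryl group on the carbinol and bringing in ring C by cross-coupling at the chlorine-bearing carbon, which then becomes C1. Amide 6 would be reduced with iBu2AlH (CH2Cl2, −78 °C) to rac-(1S,3R)-2,2-dichloro-1,3-dimethylcyclopropane-1-carbaldehyde F1. Commercial 5-bromo-2-methoxyphenol would be benzylated as in step 4 to 2-(benzyloxy)-4-bromo-1-methoxybenzene F2, which on bromine–lithium exchange (n-BuLi, THF, −78 °C) gives [3-(benzyloxy)-4-methoxyphenyl]lithium F3. Addition of this to F1 should give the secondary carbinol rac-[3-(benzyloxy)-4-methoxyphenyl][(1S,3R)-2,2-dichloro-1,3-dimethylcyclopropyl]methanol F4, either carbinol epimer being usable. SnCl4 (CH2Cl2, −78 °C) should then effect the same cationic benzannulation, now with a single ring available and closure para to the benzyloxy group, to give 6-(benzyloxy)-1-chloro-7-methoxy-2,3-dimethylnaphthalene F5. Suzuki–Miyaura coupling with (3,4,5-trimethoxyphenyl)boronic acid (Pd(OAc)2, SPhos, K3PO4, toluene–water, 100 °C) should give 6-(benzyloxy)-7-methoxy-2,3-dimethyl-1-(3,4,5-trimethoxyphenyl)naphthalene F6, and hydrogenolysis of the benzyl ether (H2, Pd/C, THF–MeOH) gives 16.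

Step 5. The aryllithium may attack the ketone on the face opposite to the one assumed, or discriminate poorly between the two faces, so that the C1 epimer is formed and the cyclisation is steered towards ring C. The fallback sets out from 6 and comes back to the route at 13; it inverts the order in which the two aryl groups are introduced. Aryllithium 12 would be added to amide 6 (THF, −78 to 0 °C) to give rac-[4-(benzyloxy)-3-methoxyphenyl][(1S,3R)-2,2-dichloro-1,3-dimethylcyclopropyl]methanone F7, and aryllithium 8 would then be added to F7 (THF, −78 °C). Because the two aryl groups exchange roles, the facial preference that gave the wrong epimer in step 5 should now give 13.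

Step 2. Acyl substitution at the crowded cyclopropyl ester may be slow, and prolonged exposure to the Grignard base may bring on chlorine–magnesium exchange or ring opening. The fallback sets out from 4 and comes back to the route at 6. Saponification (NaOH, MeOH–H2O, reflux; then HCl) should give rac-(1S,3R)-2,2-dichloro-1,3-dimethylcyclopropane-1-carboxylic acid F8. Oxalyl chloride with catalytic DMF (CH2Cl2, rt) converts it into rac-(1S,3R)-2,2-dichloro-1,3-dimethylcyclopropane-1-carbonyl chloride F9, and acylation of N,O-dimethylhydroxylamine hydrochloride with F9 (Et3N, CH2Cl2, 0 °C) gives 6.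

Further compounds
F1 | step 6 | rac-(1S,3R)-2,2-dichloro-1,3-dimethylcyclopropane-1-carbaldehyde | O=C[C@]1(C)[C@@H](C)C1(Cl)Cl
F2 | step 6 | 2-(benzyloxy)-4-bromo-1-methoxybenzene | COc1ccc(Br)cc1OCc1ccccc1
F3 | step 6 | [3-(benzyloxy)-4-methoxyphenyl]lithium | [Li]c1ccc(OC)c(OCc2ccccc2)c1
F4 | step 6 | rac-[3-(benzyloxy)-4-methoxyphenyl][(1S,3R)-2,2-dichloro-1,3-dimethylcyclopropyl]methanol, carbinol epimers not distinguished | COc1ccc(cc1OCc1ccccc1)C(O)[C@]1(C)[C@@H](C)C1(Cl)Cl
F5 | step 6 | 6-(benzyloxy)-1-chloro-7-methoxy-2,3-dimethylnaphthalene | COc1cc2c(Cl)c(C)c(C)cc2cc1OCc1ccccc1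
F6 | step 6 | 6-(benzyloxy)-7-methoxy-2,3-dimethyl-1-(3,4,5-trimethoxyphenyl)naphthalene | COc1cc2c(-c3cc(OC)c(OC)c(OC)c3)c(C)c(C)cc2cc1OCc1ccccc1
F7 | step 5 | rac-[4-(benzyloxy)-3-methoxyphenyl][(1S,3R)-2,2-dichloro-1,3-dimethylcyclopropyl]methanone | COc1cc(ccc1OCc1ccccc1)C(=O)[C@]1(C)[C@@H](C)C1(Cl)Cl
F8 | step 2 | rac-(1S,3R)-2,2-dichloro-1,3-dimethylcyclopropane-1-carboxylic acid | OC(=O)[C@]1(C)[C@@H](C)C1(Cl)Cl
F9 | step 2 | rac-(1S,3R)-2,2-dichloro-1,3-dimethylcyclopropane-1-carbonyl chloride | ClC(=O)[C@]1(C)[C@@H](C)C1(Cl)Cl
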